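Numbering the lactone carbonyl carbon C1 and the O-bound methylene C32, the 33-membered ring (O, C1–C32) is an unbranched chain of 31 methylenes without any stereocentre. The C7–C8 bond is therefore an ordinary CH2–CH2 link that can be born as an alkene and leave no trace. The key step makes the target in one vessel from the acyclic ester hexacos-25-en-1-yl oct-7-enoate: a ruthenium alkylidene joins C7 to C8 with loss of ethene, closing the ring, and the same ruthenium charge, turned into a hydride by H2, saturates the new alkene. The diene comes in two steps from three commercial pieces: oct-7-enoic acid (C1–C7) and a C10 + C16 pair (C8–C32).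

Key step: step 3

Remark: 10-bromodec-1-ene, 16-bromohexadecan-1-ol and oct-7-enoic acid are taken as catalogue chemicals; the target has no stereocentre, so no stereocontrol is needed.

Step 1
Reactants: 1 10-bromodec-1-ene; 2 16-bromohexadecan-1-ol
Product: 4 hexacos-25-en-1-ol, via dec-9-en-1-ylmagnesium bromide 3 (not isolated)
Conditions: 1 (2.5 equiv), Mg, THF, 40 °C; then 2, Li2CuCl4 (3 mol %), THF, −20 °C to rt; aq. NH4Cl
Reagents that add atoms: none
Why: A Kochi-type copper-catalysed sp3–sp3 cross-coupling of a primary alkylmagnesium bromide with a primary alkyl bromide should join the C10 and C16 chains; the first equivalent of 3 only deprotonates the hydroxyl group of 2 (released as dec-1-ene), the resulting alkoxide is inert, and neither terminal alkene takes part.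

Step 2
Reactants: 4 hexacos-25-en-1-ol; 5 oct-7-enoic acid
Product: 6 hexacos-25-en-1-yl oct-7-enoate
Conditions: DCC (1.2 equiv), DMAP (0.1 equiv), CH2Cl2, 0 °C to 30 °C
Reagents that add atoms: none
Why: Steglich esterification: DCC activates 5 as its O-acylisourea and DMAP relays the acyl group to the primary alcohol 4 under neutral conditions that cannot move either terminal double bond.

Step 3
Reactants: 6 hexacos-25-en-1-yl oct-7-enoate
Product: 8 1-oxacyclotritriacontan-2-one, via 1-oxacyclotritriacont-8-en-2-one 7 (not isolated)
Conditions: second-generation Grubbs catalyst RuCl2(H2IMes)(PCy3)(=CHPh) (5 mol %), ClCH2CH2Cl, 1 mM (6 added over 12 h), 45 °C, Ar sparge; then H2 (7 bar), 70 °C, same vessel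
Reagents that add atoms: none
Why: The Ru benzylidene exchanges with one terminal alkene of 6, the new alkylidene adds [2+2] to the other terminal alkene, and the ruthenacyclobutane opens to release ring alkene 7 with C7 bound to C8 while ethene is swept out; H2 then turns the Ru alkylidene into a ruthenium hydride that hydrogenates C7=C8 of 7 to the CH2–CH2 link of 8. The closest known reaction type is macrocyclic ring-closing olefin metathesis of an ω-alkenyl ω-alkenoate followed by tandem Ru-catalysed hydrogenation. The 33-membered ring closes end to end by intramolecular cycloaddition and cycloreversion at a strain-free size, where the ring–chain equilibrium, pulled by ethene loss at 1 mM, should favour the monomeric ring and return oligomers by back-biting. No stereocentre is formed, and the E/Z ratio of 7 is irrelevant because hydrogenation erases it. The step needs cyclization over oligomerization and no double-bond migration before closure; the substrate secures this by carrying only two unhindered terminal alkenes, with its single Lewis-basic ester group too remote from either to tie up the Ru alkylidene in a chelate, and by meeting a dilute catalyst solution slowly before any hydride-forming H2 is admitted.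

Compound list
1 | 10-bromodec-1-ene | C=CCCCCCCCCBr | starting material
2 | 16-bromohexadecan-1-ol | OCCCCCCCCCCCCCCCCBr | starting material
3 | dec-9-en-1-ylmagnesium bromide (not isolated) | C=CCCCCCCCC[Mg]Br | intermediate
4 | hexacos-25-en-1-ol | OCCCCCCCCCCCCCCCCCCCCCCCCC=C | intermediate
5 | oct-7-enoic acid | C=CCCCCCC(=O)O | starting material
6 | hexacos-25-en-1-yl oct-7-enoate | C=CCCCCCC(=O)OCCCCCCCCCCCCCCCCCCCCCCCCC=C | intermediate
7 | 1-oxacyclotritriacont-8-en-2-one (E/Z mixture, not isolated) | O=C1CCCCCC=CCCCCCCCCCCCCCCCCCCCCCCCCO1 | intermediate
8 | 1-oxacyclotritriacontan-2-one (dotriacontan-32-olide) | O=C1CCCCCCCCCCCCCCCCCCCCCCCCCCCCCCCO1 | target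

Total step count: 3
Longest linear sequence: 3 steps (1 or 2 → 4 → 6 → 8)

Steps most likely to fail

Step 3. Ruthenium hydride species formed by catalyst decay may walk the terminal double bonds of 6 inward before ring closure. Metathesis of the migrated alkenes would then expel propene instead of ethene and close 32- or 31-membered rings, whose saturated lactones could not be separated from 8. Intermolecular metathesis may also outrun closure of so large a ring, and saturation may stay incomplete at the low ruthenium concentration. The fallback keeps the same ring-closing bond but forms it irreversibly between two alkyne carbons that cannot migrate; it sets out from 2 and comes back at 8. Commercial nona-1,8-diyne (C#CCCCCCC#C, 4 equiv) would be monolithiated with n-BuLi (3 equiv) in THF/DMPU at −78 °C to lithium nona-1,8-diyn-1-ide F1. Alkylation of F1 with 2 at −78 °C to rt, one equivalent being consumed by the hydroxyl group, should give pentacosa-17,24-diyn-1-ol F2. Steglich esterification (DCC, DMAP, CH2Cl2) with commercial hept-6-ynoic acid (C#CCCCCC(=O)O) should give pentacosa-17,24-diyn-1-yl hept-6-ynoate F3. Eglinton oxidative coupling (Cu(OAc)2, pyridine/MeCN, 60 °C, slow addition to high dilution) should join the two terminal alkyne carbons, C7 to C8, and leave the internal alkyne untouched, giving 1-oxacyclotritriaconta-7,9,16-triyn-2-one F4. Exhaustive hydrogenation (H2, 10% Pd/C, EtOAc, 40 °C) would then deliver 8.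

Step 1. Deprotonation of 2 gives a long-chain bromomagnesium alkoxide that may precipitate from cold THF, so that cross-coupling stalls while homocoupling and β-hydride pathways consume 3. The fallback removes the acidic proton by changing the order of bond construction; it sets out from 2 and 5 and comes back at 6. Steglich esterification of 2 with 5 (DCC, DMAP, CH2Cl2) should give 16-bromohexadecyl oct-7-enoate F5. Chemoselective copper-catalysed coupling of F5 with 3 (1.2 equiv, Li2CuCl4 3 mol %, THF/NMP, 0 °C), conditions under which esters are tolerated, should give 6 directly.

Step 2. Acylation of the waxy, poorly soluble alcohol 4 may be slow enough for the O-acylisourea of 5 to rearrange by acyl migration to the unreactive N-acylurea. The fallback uses a preformed acylating agent; it sets out from 5 and comes back at 6. Treatment of 5 with oxalyl chloride (cat. DMF, CH2Cl2, 0 °C to rt) should give oct-7-enoyl chloride F6, which would acylate 4 in toluene/pyridine at 60 °C, where the alcohol is fully dissolved, to give 6.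

Further compounds
F1 | step 3 | lithium nona-1,8-diyn-1-ide | [Li]C#CCCCCCC#C
F2 | step 3 | pentacosa-17,24-diyn-1-ol | OCCCCCCCCCCCCCCCCC#CCCCCCC#C
F3 | step 3 | pentacosa-17,24-diyn-1-yl hept-6-ynoate | C#CCCCCC(=O)OCCCCCCCCCCCCCCCCC#CCCCCCC#C
F4 | step 3 | 1-oxacyclotritriaconta-7,9,16-triyn-2-one | O=C1CCCCC#CC#CCCCCCC#CCCCCCCCCCCCCCCCCO1
F5 | step 1 | 16-bromohexadecyl oct-7-enoate | C=CCCCCCC(=O)OCCCCCCCCCCCCCCCCBr
F6 | step 2 | oct-7-enoyl chloride | C=CCCCCCC(Cl)=O
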